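**Retrosynthetic overview**
1. The target is a (−)-syringaresinol core. O-4 carries a threo guaiacylglycerol unit B, which is itself etherified by an erythro unit A. O-4′ carries an erythro unit C.
2. Last cut: one hydride step on a tris(N-acyloxazolidinone) diacetate releases all three C9H2OH groups and both terminal phenols.
3. Arms: three C7–C8 aldol cuts (B by boron syn; A and C together by magnesium anti) and three ArO–C8 cuts (phenol plus bromoacetyl imide). There is no separate protecting-group step.
4. Core: the furofuran is cut at C8–C8′, both C7–O bonds and both C9–O bonds, back to two 4-allyl-2,6-dimethoxyphenols and two waters. One aerobic oxidase/peroxidase pot runs the hydration, the 8–8′ radical coupling and both ring closures.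
5. Ring order: only the two tetrahydrofuran rings are made, one directly after the other from the bis-quinone methide. The enantiomers are separated before any arm is attached.

Assumption (reading of the SMILES, lignan numbering): core 7R,8S,7′R,8′S; unit B 7R,8R (threo); unit A 7R,8S (erythro); unit C 7S,8R (erythro). Xs is (4S)-4-benzyl-2-oxooxazolidin-3-yl. Xa and Xc are mirror images of one another, each defined as 4-benzyl-2-oxooxazolidin-3-yl of the handedness that delivers the drawn configuration, Xa for unit A and Xc for unit C.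

**Step 1**
Reactants: 1 4-allyl-2,6-dimethoxyphenol (two molecules per product)
Product: 5 (±)-syringaresinol, via vinylogous quinone methide 2 (not isolated), via sinapyl alcohol 3 (not isolated), via bis-quinone methide 4 (not isolated)
Conditions: eugenol oxidase (I427A variant, cat.), horseradish peroxidase (cat.), air, KPi buffer pH 7.5/5% DMSO, 35 °C
Reagents that add atoms: water, O
Why: In this biomimetic oxidative phenol-coupling cascade the flavin oxidase dehydrogenates the p-allylphenol to 2, water adds at C9 to give 3 while O2 becomes H2O2, the peroxidase uses that H2O2 for one-electron oxidation of 3, two phenoxyl radicals join C8–C8′ in the like sense, and each 9-OH closes a tetrahydrofuran by 5-exo oxa-1,6-addition to the opposite quinone methide of 4, which fixes the cis ring fusion and both exo aryl groups (four core centres, relative configuration only, racemic).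

**Step 2**
Reactants: 5 (±)-syringaresinol
Product: 6 (−)-syringaresinol (7R,8S,7′R,8′S)
Conditions: preparative chiral SFC, cellulose tris(3,5-dimethylphenylcarbamate) phase, CO2/MeOH, 35 °C
Reagents that add atoms: none
Why: This chromatographic resolution on a polysaccharide phase changes no bond, and collecting the laevorotatory enantiomer (checked by rotation and CD) fixes the absolute configuration of the four core centres.

**Step 3**
Reactants: 7 (S)-4-benzyloxazolidin-2-one; 8 bromoacetyl bromide
Product: 10 (S)-4-benzyl-3-(bromoacetyl)oxazolidin-2-one, via N-lithio oxazolidinone 9 (not isolated)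
Conditions: n-BuLi, THF, −78 °C; then 8, −78 to 0 °C
Reagents that add atoms: none
Why: In this N-acylation of a lithiated Evans auxiliary the acyl bromide reacts far faster than the alkyl bromide, and the auxiliary stereocentre is untouched.

**Step 4**
Reactants: 11 4-benzyloxazolidin-2-one; 8 bromoacetyl bromide
Product: 13 4-benzyl-3-(bromoacetyl)oxazolidin-2-one, via N-lithio oxazolidinone 12 (not isolated)
Conditions: n-BuLi, THF, −78 °C; then 8, −78 to 0 °C
Reagents that add atoms: none
Why: This is the same N-acylation of a lithiated Evans auxiliary in whichever enantiomeric series gives unit C of 22.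

**Step 5**
Reactants: 14 vanillin; 10a 4-benzyl-3-(bromoacetyl)oxazolidin-2-one (of the sense that gives unit A of 22)
Product: 15 3-methoxy-4-(2-oxo-2-Xa-ethoxy)benzaldehyde
Conditions: K2CO3, MeCN, rt
Reagents that add atoms: none
Why: In this Williamson ether synthesis (SN2) the phenoxide displaces the activated primary bromide irreversibly, whereas attack at the imide carbonyl merely expels phenoxide again.

**Step 6**
Reactants: 6 (−)-syringaresinol; 10 (S)-4-benzyl-3-(bromoacetyl)oxazolidin-2-one
Product: 16 (−)-syringaresinol 4-O-(2-oxo-2-Xs-ethyl) mono-ether (4′-OH free)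
Conditions: 10 (0.8 equiv), K2CO3 (1 equiv), MeCN, rt; unreacted 6 recycled
Reagents that add atoms: none
Why: In this statistical mono-Williamson etherification the two phenols of C2-symmetric 6 are homotopic, so only one mono-ether can form, and keeping the bromide limiting holds the bis-ether down.

**Step 7**
Reactants: 16 mono-ether; 15 aldehyde
Product: 18 syn-aldol adduct (unit B built: 7-OH, C8 bearing C(O)Xs; 4′-OH free; B-ring O-4 bearing CH2C(O)Xa), via dibutylboron enolate 17 (not isolated)
Conditions: Bu2BOTf (2.2 equiv), iPr2NEt (2.5 equiv), CH2Cl2, −78 to 0 °C; then 15, −78 to 0 °C; pH 7 buffer, MeOH, H2O2, 0 °C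
Reagents that add atoms: none
Why: In this Evans boron syn-aldol (glycolate variant) the pre-formed (Z)-enolate 17, with its phenol parked as a borinate, reacts through a Zimmerman–Traxler chair under (4S)-auxiliary control to give the (2S,3R) imide, which is 7R,8R threo in the target, and the glycolyl imide on the aldehyde stays un-enolised because no free Bu2BOTf/amine pair is left.

**Step 8**
Reactants: 18 syn-aldol adduct; 13 4-benzyl-3-(bromoacetyl)oxazolidin-2-one
Product: 19 18 etherified at O-4′ with CH2C(O)Xc
Conditions: K2CO3, MeCN, rt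
Reagents that add atoms: none
Why: In this Williamson ether synthesis only the phenol (pKa about 10) is deprotonated by K2CO3, so the β-hydroxy imide neither undergoes retro-aldol nor epimerises.

**Step 9**
Reactants: 19 bis(glycolyl imide); 20 vanillin acetate (4-acetoxy-3-methoxybenzaldehyde)
Product: 22 tris(imide) tris(TMS ether) diacetate (units A, B and C complete at the imide level), via unit-B TMS ether 21 (not isolated)
Conditions: TMSCl (6 equiv), Et3N (7 equiv), EtOAc, rt, 1 h; then MgCl2 (0.4 equiv), 20 (3 equiv), rt, 24–48 h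
Reagents that add atoms: chlorotrimethylsilane, C[Si](C)(C)Cl
Why: In this Evans magnesium-halide-catalysed anti-aldol, run on both glycolyl imides at once, each chelated (Z)-magnesium enolate is attacked opposite its benzyl group through a boat transition state and the aldolate is trapped by TMSCl, so the hand chosen for Xa gives unit A as (2R,3R), which is 7R,8S erythro, that chosen for Xc gives unit C as (2S,3S), which is 7S,8R erythro, and the prior silylation to 21 blocks retro-aldol of unit B.

**Step 10**
Reactants: 22 tris(imide) tris(TMS ether) diacetate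
Product: 23 target CNP0316493.1
Conditions: LiBH4 (excess), THF/MeOH, 0 °C to rt; aq NH4Cl
Reagents that add atoms: none
Why: Reductive cleavage of the Evans auxiliaries with LiBH4 turns the three imides into the three C9H2OH groups, reduces off the two aryl acetates and lets the methoxide formed strip the TMS ethers, and no stereocentre is touched because hydride attacks the exocyclic carbonyls without enolisation.

**Compound list**
1 | 4-allyl-2,6-dimethoxyphenol | C=CCc1cc(OC)c(O)c(OC)c1 | starting material
2 | 4-allylidene-2,6-dimethoxycyclohexa-2,5-dien-1-one (not isolated) | C=CC=C1C=C(OC)C(=O)C(OC)=C1 | intermediate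
3 | (E)-sinapyl alcohol (not isolated) | COc1cc(/C=C/CO)cc(OC)c1O | intermediate
4 | 8,8′-linked bis(p-quinone methide), like isomer, racemic (not isolated) | OC[C@@H](C=C1C=C(OC)C(=O)C(OC)=C1)[C@@H](CO)C=C1C=C(OC)C(=O)C(OC)=C1.OC[C@H](C=C1C=C(OC)C(=O)C(OC)=C1)[C@H](CO)C=C1C=C(OC)C(=O)C(OC)=C1 | intermediate
5 | (±)-syringaresinol | COc1cc([C@@H]2OC[C@@H]3[C@H]2CO[C@H]3c2cc(OC)c(O)c(OC)c2)cc(OC)c1O.COc1cc([C@H]2OC[C@H]3[C@@H]2CO[C@@H]3c2cc(OC)c(O)c(OC)c2)cc(OC)c1O | intermediate
6 | (−)-syringaresinol (7R,8S,7′R,8′S) | COc1cc([C@@H]2OC[C@@H]3[C@H]2CO[C@H]3c2cc(OC)c(O)c(OC)c2)cc(OC)c1O | intermediate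
7 | (S)-4-benzyloxazolidin-2-one | O=C1N[C@@H](Cc2ccccc2)CO1 | starting material
8 | bromoacetyl bromide | O=C(Br)CBr | starting material
9 | N-lithio-(S)-4-benzyloxazolidin-2-one (not isolated) | [Li]N1[C@@H](Cc2ccccc2)COC1=O | intermediate
10 | (S)-4-benzyl-3-(bromoacetyl)oxazolidin-2-one | O=C(CBr)N1[C@@H](Cc2ccccc2)COC1=O | intermediate
10a | 4-benzyl-3-(bromoacetyl)oxazolidin-2-one (source of Xa; the enantiomer of 13, made likewise from the mirror image of 11; either 13 or 10a is simply 10, so only two acylations are run in all) | O=C(CBr)N1C(Cc2ccccc2)COC1=O | intermediate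
11 | 4-benzyloxazolidin-2-one (one enantiomer, source of Xc; the structures do not show the hand of Xa, Xc or their precursors) | O=C1NC(Cc2ccccc2)CO1 | starting material
12 | N-lithio-4-benzyloxazolidin-2-one (not isolated) | [Li]N1C(Cc2ccccc2)COC1=O | intermediate
13 | 4-benzyl-3-(bromoacetyl)oxazolidin-2-one | O=C(CBr)N1C(Cc2ccccc2)COC1=O | intermediate
14 | vanillin | COc1cc(C=O)ccc1O | starting material
15 | 3-methoxy-4-(2-oxo-2-Xa-ethoxy)benzaldehyde | COc1cc(C=O)ccc1OCC(=O)N1C(Cc2ccccc2)COC1=O | intermediate
16 | (−)-syringaresinol 4-O-(2-oxo-2-Xs-ethyl) mono-ether | COc1cc([C@@H]2OC[C@@H]3[C@H]2CO[C@H]3c2cc(OC)c(O)c(OC)c2)cc(OC)c1OCC(=O)N1[C@@H](Cc2ccccc2)COC1=O | intermediate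
17 | (Z)-dibutylboron enolate of 16, 4′-O-dibutylborinate (not isolated) | COc1cc([C@@H]2OC[C@@H]3[C@H]2CO[C@H]3c2cc(OC)c(OB(CCCC)CCCC)c(OC)c2)cc(OC)c1O/C=C(\OB(CCCC)CCCC)N1[C@@H](Cc2ccccc2)COC1=O | intermediate
18 | syn-aldol adduct, unit B (2S,3R) imide = 7R,8R | O=C(COc1ccc([C@@H](O)[C@@H](C(=O)N2[C@@H](Cc3ccccc3)COC2=O)Oc2c(OC)cc([C@@H]3OC[C@@H]4[C@H]3CO[C@H]4c3cc(OC)c(O)c(OC)c3)cc2OC)cc1OC)N1C(Cc2ccccc2)COC1=O | intermediate
19 | 18 with O-4′–CH2C(O)Xc | O=C(COc1ccc([C@@H](O)[C@@H](C(=O)N2[C@@H](Cc3ccccc3)COC2=O)Oc2c(OC)cc([C@@H]3OC[C@@H]4[C@H]3CO[C@H]4c3cc(OC)c(OCC(=O)N4C(Cc5ccccc5)COC4=O)c(OC)c3)cc2OC)cc1OC)N1C(Cc2ccccc2)COC1=O | intermediate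
20 | vanillin acetate | COc1cc(C=O)ccc1OC(C)=O | starting material
21 | 19 as unit-B 7-O-TMS ether (not isolated) | O=C(COc1ccc([C@@H](O[Si](C)(C)C)[C@@H](C(=O)N2[C@@H](Cc3ccccc3)COC2=O)Oc2c(OC)cc([C@@H]3OC[C@@H]4[C@H]3CO[C@H]4c3cc(OC)c(OCC(=O)N4C(Cc5ccccc5)COC4=O)c(OC)c3)cc2OC)cc1OC)N1C(Cc2ccccc2)COC1=O | intermediate
22 | tris(imide) tris(TMS ether) diacetate (A 2R,3R; B 2S,3R; C 2S,3S) | COc1cc([C@@H](O[Si](C)(C)C)[C@H](C(=O)N6C(Cc7ccccc7)COC6=O)Oc2ccc([C@@H](O[Si](C)(C)C)[C@@H](C(=O)N6[C@@H](Cc7ccccc7)COC6=O)Oc3c(OC)cc([C@@H]4OC[C@@H]5[C@H]4CO[C@H]5c4cc(OC)c(O[C@H](C(=O)N6C(Cc7ccccc7)COC6=O)[C@@H](O[Si](C)(C)C)c5ccc(OC(C)=O)c(OC)c5)c(OC)c4)cc3OC)cc2OC)ccc1OC(C)=O | intermediate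
23 | CNP0316493.1 | COc1cc([C@@H](O)[C@H](CO)Oc2ccc([C@@H](O)[C@@H](CO)Oc3c(OC)cc([C@@H]4OC[C@@H]5[C@H]4CO[C@H]5c4cc(OC)c(O[C@H](CO)[C@@H](O)c5ccc(O)c(OC)c5)c(OC)c4)cc3OC)cc2OC)ccc1O | target

**Total steps:** 10. **Longest linear sequence:** 7 (steps 1, 2, 6, 7, 8, 9, 10).

**Steps most likely to fail**

Step 9 is the riskiest. The magnesium anti-aldol is established for alkyl-substituted imides, and here it must work on two aryloxyacetyl imides at once, one of which carries the hindered 2,6-dimethoxyphenoxy group. The anti/syn ratio could therefore be poor. The fallback sets out from 19 and comes back at 23. Catalytic soft enolisation is given up. Instead, 19 is converted with Bu2BOTf/iPr2NEt into its two stoichiometric, carbonyl-chelated boron enolates, and a third equivalent parks the unit-B hydroxyl as a borinate. Aldehyde 20 is then added pre-complexed with Et2AlCl at −78 °C. Bond formation goes through an open transition state on the same enolate face, so the anti sense is kept. Oxidative work-up gives the tris(imide) triol diacetate F1, which LiBH4 in THF/MeOH reduces directly to 23.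

Step 7 is the second risk. The electrophile 15 carries an enolisable glycolyl imide, and the nucleophile carries a free phenol. Proton or boron scrambling would give self-aldol products. The fallback sets out from 16 and comes back at 18. The same boron enolate 17 is added to the simple aldehyde 20, giving the unit-B aldol acetate F2. The aryl acetate is removed with NH4OAc in aqueous MeOH to give the bisphenol F3. The less hindered guaiacyl phenol of F3 is then alkylated in preference to the doubly ortho-substituted syringyl phenol, using one equivalent of 10a with K2CO3 in MeCN, and this gives 18.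

Step 1 is the third risk. It depends on a tailored oxidase, runs at low millimolar concentration, and the peroxidase can over-oxidise the product. The fallback sets out from 1 and comes back at 5. Compound 1 is oxidised with Ag2O in CH2Cl2 to 2 as a discrete solution species. Acetic acid adds to 2 in 1,8 fashion to give (E)-sinapyl acetate F4. Methanolysis with K2CO3 in MeOH delivers 3 as an isolated solid. In a separate operation, 3 is dimerised with CuSO4/air or FeCl3 in aqueous acetone to 5.

**Further compounds**
F1 | step 9 | tris(imide) triol diacetate | COc1cc([C@@H](O)[C@H](C(=O)N6C(Cc7ccccc7)COC6=O)Oc2ccc([C@@H](O)[C@@H](C(=O)N6[C@@H](Cc7ccccc7)COC6=O)Oc3c(OC)cc([C@@H]4OC[C@@H]5[C@H]4CO[C@H]5c4cc(OC)c(O[C@H](C(=O)N6C(Cc7ccccc7)COC6=O)[C@@H](O)c5ccc(OC(C)=O)c(OC)c5)c(OC)c4)cc3OC)cc2OC)ccc1OC(C)=O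
F2 | step 7 | unit-B aldol acetate | CC(=O)Oc1ccc([C@@H](O)[C@@H](C(=O)N2[C@@H](Cc3ccccc3)COC2=O)Oc2c(OC)cc([C@@H]3OC[C@@H]4[C@H]3CO[C@H]4c3cc(OC)c(O)c(OC)c3)cc2OC)cc1OC
F3 | step 7 | bisphenol | Oc1ccc([C@@H](O)[C@@H](C(=O)N2[C@@H](Cc3ccccc3)COC2=O)Oc2c(OC)cc([C@@H]3OC[C@@H]4[C@H]3CO[C@H]4c3cc(OC)c(O)c(OC)c3)cc2OC)cc1OC
F4 | step 1 | (E)-sinapyl acetate | COc1cc(/C=C/COC(C)=O)cc(OC)c1O
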